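## Structural features

The target is a linear trimer of three 2-(4-hydroxyphenyl)chroman (flavan) units, each with a phloroglucinol-type ring A, a pyran ring C and a 4-hydroxyphenyl ring B. C4 of the top unit is bonded to C8 of the middle unit, and C4 of the middle unit to C8 of the bottom unit. Its nine stereocentres form three contiguous C2/C3/C4 triads: the top unit is (2S,3S,4R) and the middle unit (2R,3R,4S), both all-cis and therefore pseudo-enantiomeric, while the bottom unit is a (2S,3S,4R) flavan-3,4-diol with 2,3-cis and 3,4-trans hydroxyls. The C4 atoms of the top and middle units are diarylmethines flanked by four oxygenated ortho positions. The fragile features are the electron-rich rings A, the acid-labile C4–C8 interflavan bonds and the bottom C4 hydroxyl, a benzylic alcohol that ionises under mild acid. The real difficulty is the cis relationship between O3 and the C4 aryl group in the two upper units: an arene adds to a C4 cation anti to O3, so cation coupling gives the 3,4-trans isomer, and the crowded diarylmethine is hard to make by any carbon–aryl coupling. The key step uses the O1–C8a–C4a–C4 array of the top unit: with a free phenol at O1 and a leaving group on C4 it becomes an o-quinone methide, so C4 (already carrying middle ring A) accepts C3 of a glycolate unit and O1 accepts its carbonyl carbon C2, closing ring C with O3 cis to the aryl group.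

## Logic of the disconnections

35 to 34: the twelve O–CH2Ph bonds are cut last. Benzyl is the one group that tolerates organolithium and Grignard reagents, carbonate, BF3·OEt2 and DDQ and leaves under neutral conditions that spare the interflavan bonds. All phenols and two secondary alcohols are then masked by one group. The forward step must stop before the benzylic C4–OH of the bottom unit is hydrogenolysed.

34 to 33: the bottom C4–O bond is cut. A C4 oxygen would not survive the Lewis-acid reductions used earlier, so it is introduced after the skeleton is complete. The bottom unit can then be carried as a plain 2,3-cis flavan. The oxidant must choose the bottom C4 methylene over the two diarylmethine C–H bonds and deliver water anti to O3.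

33 to 32 to 31: the middle C2–H bond and the C2–ring B bond are cut. C2 is the one ring C centre the annulation does not set; as a carbonyl it accepts 14, and the resulting hemiketal is reduced under control of the cis C3/C4 pair. This removes ring B and one stereocentre. The forward steps need a single addition to an aryl ester and hydride delivery anti to both substituents.

31 to 29 and 10 (through 30): the middle C3–C4 and O1–C2 bonds are cut, the same annulation as the key step but with the mirror-image catalyst because the middle triad is pseudo-enantiomeric to the top one. Ring C and two stereocentres of the middle unit disappear. The catalyst must override the resident stereocentres.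

29 to 28 to 18 and 25 (through 26 and 27): the C–S bond and then the bond between middle C4 and bottom C8 are cut. The benzhydryl carbon is at the alcohol oxidation level, so it comes from an aldehyde and an aryl nucleophile. This splits the molecule into two fragments of similar size. A hindered aryllithium must add to a hindered aldehyde that carries an acidic phenol.

18 to 17 to 16: the formyl C–C bond at middle C4a and the O–Si bond are cut. After desilylation only one position ortho to the phenol is free, and it is exactly C4a. Middle ring A reverts to the simple aryl group that passed through the key step. The formylation must be ortho-specific on a crowded phenol.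

16 to 15 to 12: the top C2–H and C2–ring B bonds are cut, as for the middle unit. This leaves a lactone with only the C3/C4 pair.

12 to 7 and 10 (through 11), the key disconnection: the top C3–C4 and O1–C2 bonds are cut. C4 is formed with the middle ring A already on it, so the tetra-ortho-substituted diarylmethine never has to be made by aryl coupling, and the 3,4-cis pair comes from one catalytic step. The benzhydryl centre of 7 is erased in 11, so 7 may be racemic. The two aryl rings of 7 differ only in the oxygen substituent, so a silyl shift between the two phenolic oxygens would be degenerate. The forward step needs cis selectivity and enolate face control at a very hindered methide carbon.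

7 to 6 to 3 and 4 (through 5): the C–S bond and the benzhydryl C–C bond are cut, giving two phloroglucinol pieces. The phenol that must be free in 7 is carried as its lithium salt, so no extra protecting group is needed. The addition must be quenched cold to prevent silyl transfer to the new alkoxide.

3 to 2 to 1, 4 to 1, 10 to 8 and 9, and 14 to 13: the O–Si, formyl C–C, C–Br, ester C–O and C–Mg bonds are cut. Both halves of 7 then come from the single phenol 1 by two ortho-selective substitutions, and 14 is prepared once as a stock reagent that supplies ring B to all three units.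

25 to 24 to 23 to 22 to 20 and 10 (through 21) to 19 to 2: the C8–Br bond, C2–H, C2–ring B, then C3–C4 and O1–C2, then C–S and the carbinol C–H are cut. The bottom flavan is made by the same annulation and relay, without a C4 substituent, from the intermediate 2 already in hand and with the same catalyst enantiomer as for 12. Here the catalyst alone must set C3.

## Other disconnections considered

Alternative 1: The cut is the C3=C4 bond of a middle-unit 2H-chromene. The forward step is ring-closing metathesis of diene A1 (an aryl 1-arylallyl ether with an ortho 1,1-diarylethylene) using the second-generation Grubbs catalyst RuCl2(=CHPh)(PCy3)(H2IMes), giving chromene A2 and ethylene.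
- In its favour: C2 comes from a chiral 1-arylallyl alcohol set in a separate operation, and the conditions are neutral and tolerate benzyl ethers.
- Against it: the alkylidene must close onto an ethylene bearing two 2,6-disubstituted aryl groups to make a trisubstituted olefin. A2 also lacks both O3 and H4. Hydroboration–oxidation would add anti to the C2 aryl group and syn across the double bond, which should give the 2,3-trans, 3,4-trans isomer, so C3 would need correction. A2 carries hydrogen at C8, so the all-cis top unit still has to be attached, and cation coupling cannot do that.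
- Comparison: on structure the chosen annulation sets two stereocentres in the ring-forming step and A1 to A2 sets none. On mechanism the metathesis is the equal or the better in functional-group tolerance, and better in that C2 is fixed independently and no quinone methide geometry matters. On step economy it is worse by several corrective steps per unit.

Alternative 2: The cut is the C2=C3 bond of a top-unit 4H-chromene with C4 already in place. An aryl benzoate would be methylenated with Cp2Ti(μ-Cl)(μ-CH2)AlMe2 to enol ether A3. Metathesis with Mo(=CHCMe2Ph)(=N-2,6-i-Pr2C6H3)[OCMe(CF3)2]2 or the second-generation Grubbs catalyst would then give 4H-chromene A4.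
- In its favour: the C4 configuration is decoupled from ring closure and can be checked beforehand, the closure has no diastereoselectivity question, and the enol ether is a handle for oxygenating C3.
- Against it: reagents would approach A4 anti to the C4 aryl group, so hydroboration or epoxidation should place O3 trans to that group, the opposite of what the all-cis triad needs. Enol ether metathesis and the methylenation of a hindered aryl ester are demanding. An enantioselective route to a vinyl diarylmethine with two 2,6-disubstituted aryl groups is also needed.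
- Comparison: it is the equal of the chosen plan in avoiding a cationic aryl coupling and in building the diarylmethine early, and better in that C4 does not depend on quinone methide geometry. It is worse in bond and stereocentre count of the key step (one bond, no stereocentre), in stereochemical fit at C3 and in step count.

Alternative 3: The cut is the bottom C4–C4a bond. The forward step is an intramolecular Friedel–Crafts hydroxyalkylation of α-benzyloxy aldehyde A5 under a mild Lewis acid such as MgBr2·OEt2, giving carbinol A6, which is identical with 34.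
- In its favour: the C4 oxygen arrives with the carbon skeleton, so no late oxidation has to discriminate between the bottom methylene and the two diarylmethine hydrogens. On this point it is better than step 24. The attacking ring carbon is very nucleophilic.
- Against it: the product is a more ionisable benzylic alcohol than the aldehyde is an electrophile, so further arylation or elimination threatens under the same acid. A5 has an aryloxy group β to the aldehyde and an epimerisable α-centre. The 3,4-trans outcome depends on a Felkin-versus-chelation balance. The acyclic C2/C3 pair would have to be attached as an aryl ether of a hindered phenol late in the synthesis.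
- Comparison: on structure it solves only the bottom ring and leaves both all-cis units to the chosen chemistry. On mechanism it avoids an oxidant (better) but risks over-reaction (worse). On step economy it is worse, because the bottom unit can no longer enter as the finished flavan 25.

Key step: step 7

Assumption: each unit is numbered as a flavan (O1, C2, C3, C4, C4a, C5 to C8, C8a); "top" is the unit whose C4 carries middle ring A, and "bottom" is the flavan-3,4-diol.

Assumption: T-4-yl means the all-cis top residue (2S,3S)-3,5,7-tris(benzyloxy)-2-[4-(benzyloxy)phenyl]chroman-4-yl, with the C4 bond cis to the 3-benzyloxy and 2-aryl groups. B-8-yl means the 2,3-cis bottom residue (2S,3S)-3,5,7-tris(benzyloxy)-2-[4-(benzyloxy)phenyl]chroman-8-yl.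

Assumption: the sense of induction of the aminoindanol-derived triazolium chlorides (C21H22ClN3O) is assigned by analogy. The (5aR,10bS) salt is written for the 3S lactones and the (5aS,10bR) salt for the 3R lactone; if a trial on 20 shows the opposite sense, the two salts are exchanged and nothing else changes.

Assumption: 6, 7, 28 and 29 are used as mixtures at the benzhydryl carbon, because that centre is erased in the quinone methide.

Assumption: the arylmagnesium reagent 14 is prepared once as a titrated THF stock solution kept under argon and drawn on in steps 9, 16 and 22.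

Step 1
Reactants: 1 3,5-bis(benzyloxy)phenol
Product: 2 4,6-bis(benzyloxy)-2-hydroxybenzaldehyde
Conditions: MgCl2 (anhydrous, 1.5 equiv), Et3N (3.8 equiv), (CH2O)n (6 equiv), MeCN, reflux; 1 M HCl
Reagents that add atoms: paraformaldehyde (as formaldehyde), C=O
Why: Casnati–Skattebøl ortho-formylation: the magnesium phenoxide delivers formaldehyde to the ortho carbon through a chelate and a second formaldehyde oxidises the benzylic alkoxide by hydride transfer; both ortho positions of 1 are equivalent and the para position is not reached, so one regioisomer should form.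

Step 2
Reactants: 2 4,6-bis(benzyloxy)-2-hydroxybenzaldehyde
Product: 3 4,6-bis(benzyloxy)-2-(triisopropylsilyloxy)benzaldehyde
Conditions: TIPSOTf (1.2 equiv), 2,6-lutidine (2 equiv), CH2Cl2, 0 °C
Reagents that add atoms: triisopropylsilyl trifluoromethanesulfonate, CC(C)[Si](OS(=O)(=O)C(F)(F)F)(C(C)C)C(C)C
Why: O-silylation of the hydrogen-bonded phenol with the reactive silyl triflate; the bulky silyl ether should withstand the later carbonate, Grignard and BF3·OEt2 steps and marks the oxygen that becomes O1 of the middle unit.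

Step 3
Reactants: 1 3,5-bis(benzyloxy)phenol
Product: 4 3,5-bis(benzyloxy)-2-bromophenol
Conditions: NBS (1.0 equiv), i-Pr2NH (10 mol%), CH2Cl2, −78 to −20 °C
Reagents that add atoms: N-bromosuccinimide, O=C1CCC(=O)N1Br
Why: Amine-mediated ortho-bromination of a phenol (electrophilic aromatic substitution): the N-bromoamine formed in situ is hydrogen-bonded to the phenolic OH and transfers bromine to the adjacent carbon; the two ortho positions are equivalent and any 4-bromo isomer is removed by chromatography.

Step 4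
Reactants: 4 3,5-bis(benzyloxy)-2-bromophenol; 3 4,6-bis(benzyloxy)-2-(triisopropylsilyloxy)benzaldehyde
Product: 6 rac-[2,4-bis(benzyloxy)-6-hydroxyphenyl][2,4-bis(benzyloxy)-6-(triisopropylsilyloxy)phenyl]methanol, via lithium 2-lithiophenoxide 5 (not isolated)
Conditions: 4, t-BuLi (3.1 equiv), THF, −78 °C; then 3, −78 °C; H2O at −78 °C
Reagents that add atoms: none
Why: The first equivalent of t-BuLi deprotonates the phenol and the next two effect bromine–lithium exchange; the ortho-lithiated phenoxide 5 adds to the non-enolisable aldehyde (1,2-addition). The cold quench forestalls transfer of the silyl group to the new alkoxide; the carbinol centre forms racemic and is erased in step 7.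

Step 5
Reactants: 6 rac-[2,4-bis(benzyloxy)-6-hydroxyphenyl][2,4-bis(benzyloxy)-6-(triisopropylsilyloxy)phenyl]methanol
Product: 7 rac-3,5-bis(benzyloxy)-2-{[2,4-bis(benzyloxy)-6-(triisopropylsilyloxy)phenyl](4-methylbenzenesulfonyl)methyl}phenol
Conditions: p-TolSO2H (1.5 equiv), CH2Cl2, 0 °C to rt
Reagents that add atoms: p-toluenesulfinic acid, Cc1ccc(cc1)S(=O)O
Why: Acid-promoted ionisation of the doubly activated benzhydrol (SN1 through the benzhydryl cation/o-quinone methide) and S-alkylation of the sulfinate; the sulfone is a bench-stable store for the quinone methide, and the silyl ether leaves a single free phenol for the later lactonisation.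

Step 6
Reactants: 8 benzyloxyacetyl chloride; 9 4-nitrophenol
Product: 10 4-nitrophenyl 2-(benzyloxy)acetate
Conditions: Et3N (1.2 equiv), CH2Cl2, 0 °C
Reagents that add atoms: none
Why: Nucleophilic acyl substitution (O-acylation of the phenol); the 4-nitrophenyl ester is active enough to acylate a carbene yet stable on storage.

Step 7
Reactants: 7 rac-3,5-bis(benzyloxy)-2-{[2,4-bis(benzyloxy)-6-(triisopropylsilyloxy)phenyl](4-methylbenzenesulfonyl)methyl}phenol; 10 4-nitrophenyl 2-(benzyloxy)acetate
Product: 12 (3S,4R)-3,5,7-tris(benzyloxy)-4-[2,4-bis(benzyloxy)-6-(triisopropylsilyloxy)phenyl]chroman-2-one, via o-quinone methide 11 (not isolated)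
Conditions: 10 (1.5 equiv), (5aR,10bS)-2-mesityl-5a,10b-dihydro-4H,6H-indeno[2,1-b][1,2,4]triazolo[4,3-d][1,4]oxazin-2-ium chloride (15 mol%), Cs2CO3 (2.5 equiv), 4 Å molecular sieves, THF, 0 °C to rt
Reagents that add atoms: none
Why: Cs2CO3 deprotonates the phenol of 7 and sulfinate is expelled (E1cB) to give o-quinone methide 11, tempered by its two benzyloxy groups, while the carbene from the triazolium salt is acylated by 10, releases 4-nitrophenoxide and is deprotonated to the azolium enolate. The enolate carbon adds to the methide carbon (Michael addition, bond C3–C4) and the rearomatised phenoxide acylates the acyl azolium (bond O1–C2), which frees the carbene. The closest known reaction type is the carbene-catalysed formal [4+2] annulation of azolium enolates with o-quinone methides to cis-3,4-disubstituted dihydrocoumarins. Ring C closes by a 6-exo-trig acyl transfer that completes an endo-type hetero-Diels–Alder sense of addition. C3 is set by the catalyst, whose aminoindanol backbone and N-mesityl group expose one enolate face, which should give 3S. C4 is set relative to C3 by the endo-type transition state, in which the methide aryl group points away from the azolium, which should give the 3,4-cis lactone (4R). The step needs C-alkylation rather than O-acylation of the phenol and cis rather than trans selectivity; the first is secured because the hindered phenoxide loses sulfinate faster than it is acylated, the second because the mild heterogeneous carbonate should not epimerise the kinetic cis product at C3 at 0 °C. The benzhydryl stereocentre of 7 is lost in planar 11, so the racemate is fully usable.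

Step 8
Reactants: 13 1-(benzyloxy)-4-bromobenzene
Product: 14 4-(benzyloxy)phenylmagnesium bromide
Conditions: Mg turnings (1.3 equiv, activated with a crystal of I2), THF, rt to 40 °C; decanted, titrated, stored under argon
Reagents that add atoms: magnesium, [Mg]
Why: Grignard formation by oxidative insertion of magnesium into the aryl C–Br bond; the benzyl ether is inert to the arylmagnesium species, and the titrated THF solution is a storable stock that supplies ring B in steps 9, 16 and 22.

Step 9
Reactants: 12 (3S,4R)-3,5,7-tris(benzyloxy)-4-[2,4-bis(benzyloxy)-6-(triisopropylsilyloxy)phenyl]chroman-2-one; 14 4-(benzyloxy)phenylmagnesium bromide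
Product: 15 (3S,4R)-3,5,7-tris(benzyloxy)-2-[4-(benzyloxy)phenyl]-4-[2,4-bis(benzyloxy)-6-(triisopropylsilyloxy)phenyl]chroman-2-ol
Conditions: 14 (1.2 equiv, THF solution) added to 12, THF, −78 to −30 °C; H2O at −30 °C
Reagents that add atoms: none
Why: Grignard 1,2-addition to the lactone carbonyl: the bromomagnesium hemiketal alkoxide, chelated by the 3-benzyloxy oxygen, should persist in the cold, and any ring-opened 4-(benzyloxy)phenyl ketone is deactivated by its para oxygen, so a second addition is held back, while the weakly basic arylmagnesium reagent should not deprotonate C3. The lactol and its ring-opened hydroxy ketone tautomer both converge in step 10.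

Step 10
Reactants: 15 (3S,4R)-3,5,7-tris(benzyloxy)-2-[4-(benzyloxy)phenyl]-4-[2,4-bis(benzyloxy)-6-(triisopropylsilyloxy)phenyl]chroman-2-ol
Product: 16 (2S,3S,4R)-3,5,7-tris(benzyloxy)-2-[4-(benzyloxy)phenyl]-4-[2,4-bis(benzyloxy)-6-(triisopropylsilyloxy)phenyl]chromane
Conditions: Et3SiH (5 equiv), BF3·OEt2 (2.5 equiv), CH2Cl2, −78 to −30 °C
Reagents that add atoms: none
Why: Ionic hydrogenation of a hemiketal (Lewis acid-promoted lactol reduction as used for C-aryl glycosides): BF3·OEt2 ionises C2–OH to the 2-aryl oxocarbenium ion and Et3SiH delivers hydride to the face anti to the pseudoaxial 3-benzyloxy group and the cis 4-aryl group. The 2-aryl group therefore ends cis to both, which sets C2 as S and completes the all-cis triad.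

Step 11
Reactants: 16 (2S,3S,4R)-3,5,7-tris(benzyloxy)-2-[4-(benzyloxy)phenyl]-4-[2,4-bis(benzyloxy)-6-(triisopropylsilyloxy)phenyl]chromane
Product: 17 3,5-bis(benzyloxy)-2-(T-4-yl)phenol
Conditions: Bu4NF (1.1 equiv), AcOH (1.1 equiv), THF, 0 °C
Reagents that add atoms: none
Why: Fluoride cleavage of the aryl silyl ether, driven by Si–F bond formation; acetic acid buffers the phenoxide, and the benzyl ethers and flavan stereocentres are inert.

Step 12
Reactants: 17 3,5-bis(benzyloxy)-2-(T-4-yl)phenol
Product: 18 4,6-bis(benzyloxy)-2-hydroxy-3-(T-4-yl)benzaldehyde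
Conditions: MgCl2 (anhydrous, 2 equiv), Et3N (4 equiv), (CH2O)n (8 equiv), THF, reflux; aq. NH4Cl
Reagents that add atoms: paraformaldehyde (as formaldehyde), C=O
Why: Casnati–Skattebøl ortho-formylation as in step 1: the chelating magnesium phenoxide restricts attack to an ortho carbon and only one is free, so the formyl group enters at the carbon that becomes middle C4a and itself becomes middle C4.

Step 13
Reactants: 2 4,6-bis(benzyloxy)-2-hydroxybenzaldehyde
Product: 19 3,5-bis(benzyloxy)-2-(hydroxymethyl)phenol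
Conditions: NaBH4 (1.0 equiv), THF/MeOH, 0 °C
Reagents that add atoms: none
Why: Hydride reduction of the aldehyde to the benzylic alcohol; the electron-rich salicyl alcohol is kept neutral and used at once.

Step 14
Reactants: 19 3,5-bis(benzyloxy)-2-(hydroxymethyl)phenol
Product: 20 3,5-bis(benzyloxy)-2-[(4-methylbenzenesulfonyl)methyl]phenol
Conditions: p-TolSO2H (3 equiv), CH2Cl2, 0 °C
Reagents that add atoms: p-toluenesulfinic acid, Cc1ccc(cc1)S(=O)O
Why: SN1-type substitution of the o-hydroxybenzyl alcohol by sulfinate through the o-quinone methide, as in step 5; excess sulfinic acid should outcompete self-condensation of the electron-rich ring.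

Step 15
Reactants: 20 3,5-bis(benzyloxy)-2-[(4-methylbenzenesulfonyl)methyl]phenol; 10 4-nitrophenyl 2-(benzyloxy)acetate
Product: 22 (3S)-3,5,7-tris(benzyloxy)chroman-2-one, via o-quinone methide 21 (not isolated)
Conditions: 10 (1.5 equiv), (5aR,10bS)-2-mesityl-5a,10b-dihydro-4H,6H-indeno[2,1-b][1,2,4]triazolo[4,3-d][1,4]oxazin-2-ium chloride (15 mol%), Cs2CO3 (2.5 equiv), 4 Å molecular sieves, THF, 0 °C
Reagents that add atoms: none
Why: The same carbene-catalysed formal [4+2] annulation as step 7, here with the unsubstituted o-quinone methide 21 (Michael addition of the azolium enolate, then 6-exo-trig lactonisation). The single stereocentre C3 should be set as S by the catalyst-shielded enolate face; slow release of 21 by the sparingly soluble carbonate limits its oligomerisation.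

Step 16
Reactants: 22 (3S)-3,5,7-tris(benzyloxy)chroman-2-one; 14 4-(benzyloxy)phenylmagnesium bromide
Product: 23 (3S)-3,5,7-tris(benzyloxy)-2-[4-(benzyloxy)phenyl]chroman-2-ol
Conditions: 14 (1.2 equiv, THF solution) added to 22, THF, −78 to −40 °C; H2O at −40 °C
Reagents that add atoms: none
Why: Grignard 1,2-addition to the lactone carbonyl as in step 9; the weakly basic reagent and the cold quench should keep the only stereocentre (C3, α to the carbonyl) from enolising.

Step 17
Reactants: 23 (3S)-3,5,7-tris(benzyloxy)-2-[4-(benzyloxy)phenyl]chroman-2-ol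
Product: 24 (2S,3S)-3,5,7-tris(benzyloxy)-2-[4-(benzyloxy)phenyl]chromane
Conditions: Et3SiH (5 equiv), BF3·OEt2 (2.5 equiv), CH2Cl2, −78 to −30 °C
Reagents that add atoms: none
Why: Lewis acid-promoted lactol reduction as in step 10: hydride adds to the 2-aryl oxocarbenium ion anti to the pseudoaxial 3-benzyloxy group, which should give the 2,3-cis flavan with C2 as S.

Step 18
Reactants: 24 (2S,3S)-3,5,7-tris(benzyloxy)-2-[4-(benzyloxy)phenyl]chromane
Product: 25 (2S,3S)-3,5,7-tris(benzyloxy)-2-[4-(benzyloxy)phenyl]-8-bromochromane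
Conditions: NBS (1.0 equiv), CH2Cl2, −78 to 0 °C
Reagents that add atoms: N-bromosuccinimide, O=C1CCC(=O)N1Br
Why: Electrophilic aromatic bromination; in 5,7-dialkoxyflavans C8 is the more reactive of the two free ring A positions, so one equivalent of NBS at low temperature should give the 8-bromide.

Step 19
Reactants: 25 (2S,3S)-3,5,7-tris(benzyloxy)-2-[4-(benzyloxy)phenyl]-8-bromochromane; 18 4,6-bis(benzyloxy)-2-hydroxy-3-(T-4-yl)benzaldehyde
Product: 28 3,5-bis(benzyloxy)-2-[hydroxy(B-8-yl)methyl]-6-(T-4-yl)phenol, via 8-lithioflavan 26 (not isolated), via sodium phenoxide 27 (not isolated)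
Conditions: 25 (1.3 equiv), t-BuLi (2.6 equiv), THF, −78 °C; 18, NaH (1.05 equiv), THF, 0 °C; phenoxide solution added to the aryllithium, −78 to −40 °C; H2O
Reagents that add atoms: none
Why: Bromine–lithium exchange at C8 gives 26; the acidic phenol of 18 is masked beforehand as sodium phenoxide 27, so the aryllithium is spent only on 1,2-addition to the formyl group, which should stay electrophilic through chelation of the counter-ion between the phenoxide and carbonyl oxygens. The carbinol centre forms as a mixture and is erased in step 21.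

Step 20
Reactants: 28 3,5-bis(benzyloxy)-2-[hydroxy(B-8-yl)methyl]-6-(T-4-yl)phenol
Product: 29 3,5-bis(benzyloxy)-2-[(B-8-yl)(4-methylbenzenesulfonyl)methyl]-6-(T-4-yl)phenol
Conditions: p-TolSO2H (1.5 equiv), CH2Cl2, 0 °C
Reagents that add atoms: p-toluenesulfinic acid, Cc1ccc(cc1)S(=O)O
Why: SN1-type exchange of the benzhydryl hydroxyl for sulfinate as in step 5; the weak sulfinic acid at 0 °C should leave the top C4–C8 bond and the benzyl ethers untouched.

Step 21
Reactants: 29 3,5-bis(benzyloxy)-2-[(B-8-yl)(4-methylbenzenesulfonyl)methyl]-6-(T-4-yl)phenol; 10 4-nitrophenyl 2-(benzyloxy)acetate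
Product: 31 (3R)-3,5,7-tris(benzyloxy)-4-(B-8-yl)-8-(T-4-yl)chroman-2-one with the 3,4-cis configuration, via o-quinone methide 30 (not isolated)
Conditions: 10 (2 equiv), (5aS,10bR)-2-mesityl-5a,10b-dihydro-4H,6H-indeno[2,1-b][1,2,4]triazolo[4,3-d][1,4]oxazin-2-ium chloride (20 mol%), Cs2CO3 (2.5 equiv), 4 Å molecular sieves, THF, 0 °C to rt
Reagents that add atoms: none
Why: Second carbene-catalysed formal [4+2] annulation (Michael addition, then 6-exo-trig lactonisation) with the mirror-image triazolium salt: the catalyst fixes the enolate face and hence C3 as R, and the endo-type transition state places the 3-benzyloxy group cis to the B-8-yl group at C4. The resident stereocentres are remote from the two reacting carbons, so catalyst control should dominate.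

Step 22
Reactants: 31 (3R)-3,5,7-tris(benzyloxy)-4-(B-8-yl)-8-(T-4-yl)chroman-2-one with the 3,4-cis configuration; 14 4-(benzyloxy)phenylmagnesium bromide
Product: 32 (3R)-3,5,7-tris(benzyloxy)-2-[4-(benzyloxy)phenyl]-4-(B-8-yl)-8-(T-4-yl)chroman-2-ol with the 3,4-cis configuration
Conditions: 14 (1.5 equiv, THF solution) added to 31, THF, −78 to −30 °C; H2O at −30 °C
Reagents that add atoms: none
Why: Grignard 1,2-addition to the lactone carbonyl as in step 9; the chelated tetrahedral adduct should survive until the quench.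

Step 23
Reactants: 32 (3R)-3,5,7-tris(benzyloxy)-2-[4-(benzyloxy)phenyl]-4-(B-8-yl)-8-(T-4-yl)chroman-2-ol with the 3,4-cis configuration
Product: 33 (2R,3R)-3,5,7-tris(benzyloxy)-2-[4-(benzyloxy)phenyl]-4-(B-8-yl)-8-(T-4-yl)chromane with the all-cis middle ring
Conditions: Et3SiH (5 equiv), BF3·OEt2 (2.5 equiv), CH2Cl2, −78 to −40 °C
Reagents that add atoms: none
Why: Lewis acid-promoted lactol reduction as in step 10: hydride adds to the oxocarbenium ion anti to the cis 3-benzyloxy and 4-aryl groups, which sets middle C2 as R and completes the second all-cis triad; the low temperature and short contact should spare the benzylated interflavan bonds.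

Step 24
Reactants: 33 (2R,3R)-3,5,7-tris(benzyloxy)-2-[4-(benzyloxy)phenyl]-4-(B-8-yl)-8-(T-4-yl)chromane with the all-cis middle ring
Product: 34 dodeca-O-benzyl ether of the target with the free bottom C4 hydroxyl
Conditions: DDQ (1.5 equiv), CH2Cl2/H2O (10:1), 0 °C to rt
Reagents that add atoms: water, O
Why: DDQ-mediated benzylic oxidation (hydride abstraction, then capture of the cation by water): the bottom C4 methylene gives a cation stabilised by ring A, and water enters anti to the pseudoaxial 3-benzyloxy group, which should give the 3,4-trans carbinol (C4 as R). The C4–H bonds of the top and middle units should be spared, because a planar cation there would force the 2,6-disubstituted aryl group into the plane of ring A against the 5-benzyloxy group.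

Step 25
Reactants: 34 dodeca-O-benzyl ether of the target with the free bottom C4 hydroxyl
Product: 35 CNP0159291.1
Conditions: H2 (1 atm), Pd(OH)2/C, THF/H2O, rt; filtration, freeze-drying
Reagents that add atoms: none
Why: Catalytic hydrogenolysis of the twelve benzyl ethers in a neutral medium; benzyl ethers cleave faster than the secondary benzylic C4–OH bond, so the reaction is stopped at full debenzylation, and no stereocentre is touched.

Compound list

1 | 3,5-bis(benzyloxy)phenol | Oc1cc(OCc2ccccc2)cc(OCc2ccccc2)c1 | starting material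
2 | 4,6-bis(benzyloxy)-2-hydroxybenzaldehyde | O=Cc1c(O)cc(OCc2ccccc2)cc1OCc1ccccc1 | intermediate
3 | 4,6-bis(benzyloxy)-2-(triisopropylsilyloxy)benzaldehyde | O=Cc1c(O[Si](C(C)C)(C(C)C)C(C)C)cc(OCc2ccccc2)cc1OCc1ccccc1 | intermediate
4 | 3,5-bis(benzyloxy)-2-bromophenol | Oc1cc(OCc2ccccc2)cc(OCc2ccccc2)c1Br | intermediate
5 | lithium 3,5-bis(benzyloxy)-2-lithiophenoxide | [Li]Oc1cc(OCc2ccccc2)cc(OCc2ccccc2)c1[Li] | intermediate
6 | rac-[2,4-bis(benzyloxy)-6-hydroxyphenyl][2,4-bis(benzyloxy)-6-(triisopropylsilyloxy)phenyl]methanol | CC(C)[Si](C(C)C)(C(C)C)Oc1cc(OCc9ccccc9)cc(OCc9ccccc9)c1C(O)c1c(O)cc(OCc9ccccc9)cc1OCc9ccccc9 | intermediate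
7 | rac-3,5-bis(benzyloxy)-2-{[2,4-bis(benzyloxy)-6-(triisopropylsilyloxy)phenyl](4-methylbenzenesulfonyl)methyl}phenol | CC(C)[Si](C(C)C)(C(C)C)Oc1cc(OCc9ccccc9)cc(OCc9ccccc9)c1C(c1c(O)cc(OCc9ccccc9)cc1OCc9ccccc9)S(=O)(=O)c1ccc(C)cc1 | intermediate
8 | benzyloxyacetyl chloride | O=C(Cl)COCc1ccccc1 | starting material
9 | 4-nitrophenol | Oc1ccc(cc1)[N+](=O)[O-] | starting material
10 | 4-nitrophenyl 2-(benzyloxy)acetate | O=C(COCc1ccccc1)Oc1ccc(cc1)[N+](=O)[O-] | intermediate
11 | 3,5-bis(benzyloxy)-6-{[2,4-bis(benzyloxy)-6-(triisopropylsilyloxy)phenyl]methylidene}cyclohexa-2,4-dien-1-one | CC(C)[Si](C(C)C)(C(C)C)Oc1cc(OCc9ccccc9)cc(OCc9ccccc9)c1C=C1C(=O)C=C(OCc9ccccc9)C=C1OCc9ccccc9 | intermediate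
12 | (3S,4R)-3,5,7-tris(benzyloxy)-4-[2,4-bis(benzyloxy)-6-(triisopropylsilyloxy)phenyl]chroman-2-one (3,4-cis) | CC(C)[Si](C(C)C)(C(C)C)Oc1cc(OCc9ccccc9)cc(OCc9ccccc9)c1[C@H]1c2c(OCc9ccccc9)cc(OCc9ccccc9)cc2OC(=O)[C@H]1OCc9ccccc9 | intermediate
13 | 1-(benzyloxy)-4-bromobenzene | Brc1ccc(OCc2ccccc2)cc1 | starting material
14 | 4-(benzyloxy)phenylmagnesium bromide (titrated THF stock solution) | Br[Mg]c1ccc(OCc2ccccc2)cc1 | intermediate
15 | (3S,4R)-3,5,7-tris(benzyloxy)-2-[4-(benzyloxy)phenyl]-4-[2,4-bis(benzyloxy)-6-(triisopropylsilyloxy)phenyl]chroman-2-ol (3,4-cis; C2 epimers in equilibrium with the ring-opened hydroxy ketone) | CC(C)[Si](C(C)C)(C(C)C)Oc1cc(OCc9ccccc9)cc(OCc9ccccc9)c1[C@H]1c2c(OCc9ccccc9)cc(OCc9ccccc9)cc2OC(O)(c2ccc(OCc9ccccc9)cc2)[C@H]1OCc9ccccc9 | intermediate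
16 | (2S,3S,4R)-3,5,7-tris(benzyloxy)-2-[4-(benzyloxy)phenyl]-4-[2,4-bis(benzyloxy)-6-(triisopropylsilyloxy)phenyl]chromane (all-cis) | CC(C)[Si](C(C)C)(C(C)C)Oc1cc(OCc9ccccc9)cc(OCc9ccccc9)c1[C@H]1c2c(OCc9ccccc9)cc(OCc9ccccc9)cc2O[C@@H](c2ccc(OCc9ccccc9)cc2)[C@H]1OCc9ccccc9 | intermediate
17 | 3,5-bis(benzyloxy)-2-(T-4-yl)phenol (all-cis flavan) | Oc1cc(OCc9ccccc9)cc(OCc9ccccc9)c1[C@H]3c4c(OCc9ccccc9)cc(OCc9ccccc9)cc4O[C@@H](c4ccc(OCc9ccccc9)cc4)[C@H]3OCc9ccccc9 | intermediate
18 | 4,6-bis(benzyloxy)-2-hydroxy-3-(T-4-yl)benzaldehyde | Oc1c(C=O)c(OCc9ccccc9)cc(OCc9ccccc9)c1[C@H]3c4c(OCc9ccccc9)cc(OCc9ccccc9)cc4O[C@@H](c4ccc(OCc9ccccc9)cc4)[C@H]3OCc9ccccc9 | intermediate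
19 | 3,5-bis(benzyloxy)-2-(hydroxymethyl)phenol | OCc1c(O)cc(OCc2ccccc2)cc1OCc1ccccc1 | intermediate
20 | 3,5-bis(benzyloxy)-2-[(4-methylbenzenesulfonyl)methyl]phenol | Cc1ccc(cc1)S(=O)(=O)Cc1c(O)cc(OCc2ccccc2)cc1OCc1ccccc1 | intermediate
21 | 3,5-bis(benzyloxy)-6-methylidenecyclohexa-2,4-dien-1-one | C=C1C(=O)C=C(OCc2ccccc2)C=C1OCc1ccccc1 | intermediate
22 | (3S)-3,5,7-tris(benzyloxy)chroman-2-one | c1c(OCc9ccccc9)cc(OCc9ccccc9)c2c1OC(=O)[C@@H](OCc9ccccc9)C2 | intermediate
23 | (3S)-3,5,7-tris(benzyloxy)-2-[4-(benzyloxy)phenyl]chroman-2-ol (C2 epimers in equilibrium with the hydroxy ketone) | c1c(OCc9ccccc9)cc(OCc9ccccc9)c2c1OC(O)(c1ccc(OCc9ccccc9)cc1)[C@@H](OCc9ccccc9)C2 | intermediate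
24 | (2S,3S)-3,5,7-tris(benzyloxy)-2-[4-(benzyloxy)phenyl]chromane (2,3-cis; tetra-O-benzyl-ent-epiafzelechin) | c1c(OCc9ccccc9)cc(OCc9ccccc9)c2c1O[C@@H](c1ccc(OCc9ccccc9)cc1)[C@@H](OCc9ccccc9)C2 | intermediate
25 | (2S,3S)-3,5,7-tris(benzyloxy)-2-[4-(benzyloxy)phenyl]-8-bromochromane | Brc1c(OCc9ccccc9)cc(OCc9ccccc9)c2c1O[C@@H](c1ccc(OCc9ccccc9)cc1)[C@@H](OCc9ccccc9)C2 | intermediate
26 | (2S,3S)-3,5,7-tris(benzyloxy)-2-[4-(benzyloxy)phenyl]chroman-8-yllithium | [Li]c1c(OCc9ccccc9)cc(OCc9ccccc9)c2c1O[C@@H](c1ccc(OCc9ccccc9)cc1)[C@@H](OCc9ccccc9)C2 | intermediate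
27 | sodium 3,5-bis(benzyloxy)-2-formyl-6-(T-4-yl)phenoxide | [Na+].[O-]c1c(C=O)c(OCc9ccccc9)cc(OCc9ccccc9)c1[C@H]3c4c(OCc9ccccc9)cc(OCc9ccccc9)cc4O[C@@H](c4ccc(OCc9ccccc9)cc4)[C@H]3OCc9ccccc9 | intermediate
28 | 3,5-bis(benzyloxy)-2-[hydroxy(B-8-yl)methyl]-6-(T-4-yl)phenol (both carbinol epimers) | Oc1c(C(O)c3c(OCc9ccccc9)cc(OCc9ccccc9)c4c3O[C@@H](c3ccc(OCc9ccccc9)cc3)[C@@H](OCc9ccccc9)C4)c(OCc9ccccc9)cc(OCc9ccccc9)c1[C@H]3c4c(OCc9ccccc9)cc(OCc9ccccc9)cc4O[C@@H](c4ccc(OCc9ccccc9)cc4)[C@H]3OCc9ccccc9 | intermediate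
29 | 3,5-bis(benzyloxy)-2-[(B-8-yl)(4-methylbenzenesulfonyl)methyl]-6-(T-4-yl)phenol (both epimers) | Oc1c(C(c3c(OCc9ccccc9)cc(OCc9ccccc9)c4c3O[C@@H](c3ccc(OCc9ccccc9)cc3)[C@@H](OCc9ccccc9)C4)S(=O)(=O)c3ccc(C)cc3)c(OCc9ccccc9)cc(OCc9ccccc9)c1[C@H]3c4c(OCc9ccccc9)cc(OCc9ccccc9)cc4O[C@@H](c4ccc(OCc9ccccc9)cc4)[C@H]3OCc9ccccc9 | intermediate
30 | 3,5-bis(benzyloxy)-6-[(B-8-yl)methylidene]-2-(T-4-yl)cyclohexa-2,4-dien-1-one | O=C1C(=Cc3c(OCc9ccccc9)cc(OCc9ccccc9)c4c3O[C@@H](c3ccc(OCc9ccccc9)cc3)[C@@H](OCc9ccccc9)C4)C(OCc9ccccc9)=CC(OCc9ccccc9)=C1[C@H]3c4c(OCc9ccccc9)cc(OCc9ccccc9)cc4O[C@@H](c4ccc(OCc9ccccc9)cc4)[C@H]3OCc9ccccc9 | intermediate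
31 | (3R)-3,5,7-tris(benzyloxy)-4-(B-8-yl)-8-(T-4-yl)chroman-2-one, 3-benzyloxy cis to the 4-aryl group | O=C2Oc3c(c(OCc9ccccc9)cc(OCc9ccccc9)c3[C@H]3c4c(OCc9ccccc9)cc(OCc9ccccc9)cc4O[C@@H](c4ccc(OCc9ccccc9)cc4)[C@H]3OCc9ccccc9)[C@@H](c3c(OCc9ccccc9)cc(OCc9ccccc9)c4c3O[C@@H](c3ccc(OCc9ccccc9)cc3)[C@@H](OCc9ccccc9)C4)[C@H]2OCc9ccccc9 | intermediate
32 | (3R)-3,5,7-tris(benzyloxy)-2-[4-(benzyloxy)phenyl]-4-(B-8-yl)-8-(T-4-yl)chroman-2-ol, 3,4-cis (C2 epimers in equilibrium with the hydroxy ketone) | OC2(c3ccc(OCc9ccccc9)cc3)Oc3c(c(OCc9ccccc9)cc(OCc9ccccc9)c3[C@H]3c4c(OCc9ccccc9)cc(OCc9ccccc9)cc4O[C@@H](c4ccc(OCc9ccccc9)cc4)[C@H]3OCc9ccccc9)[C@@H](c3c(OCc9ccccc9)cc(OCc9ccccc9)c4c3O[C@@H](c3ccc(OCc9ccccc9)cc3)[C@@H](OCc9ccccc9)C4)[C@H]2OCc9ccccc9 | intermediate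
33 | (2R,3R)-3,5,7-tris(benzyloxy)-2-[4-(benzyloxy)phenyl]-4-(B-8-yl)-8-(T-4-yl)chromane, middle ring all-cis (dodeca-O-benzyl trimer without the bottom 4-hydroxyl) | c9ccccc9COc1ccc([C@H]2Oc3c(c(OCc9ccccc9)cc(OCc9ccccc9)c3[C@H]3c4c(OCc9ccccc9)cc(OCc9ccccc9)cc4O[C@@H](c4ccc(OCc9ccccc9)cc4)[C@H]3OCc9ccccc9)[C@@H](c3c(OCc9ccccc9)cc(OCc9ccccc9)c4c3O[C@@H](c3ccc(OCc9ccccc9)cc3)[C@@H](OCc9ccccc9)C4)[C@H]2OCc9ccccc9)cc1 | intermediate
34 | dodeca-O-benzyl ether of the target with the free bottom C4 hydroxyl: top (2S,3S,4R), middle (2R,3R,4S), bottom (2S,3S,4R) with 4-OH trans to 3-OBn | c9ccccc9COc1ccc([C@H]2Oc3c(c(OCc9ccccc9)cc(OCc9ccccc9)c3[C@H]3c4c(OCc9ccccc9)cc(OCc9ccccc9)cc4O[C@@H](c4ccc(OCc9ccccc9)cc4)[C@H]3OCc9ccccc9)[C@@H](c3c(OCc9ccccc9)cc(OCc9ccccc9)c4c3O[C@@H](c3ccc(OCc9ccccc9)cc3)[C@@H](OCc9ccccc9)[C@@H]4O)[C@H]2OCc9ccccc9)cc1 | intermediate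
35 | CNP0159291.1, (2R,3R,4S)-2-(4-hydroxyphenyl)-4-[(2S,3S,4R)-3,4,5,7-tetrahydroxy-2-(4-hydroxyphenyl)chroman-8-yl]-8-[(2S,3S,4R)-3,5,7-trihydroxy-2-(4-hydroxyphenyl)chroman-4-yl]chromane-3,5,7-triol | Oc1ccc([C@H]2Oc3c(c(O)cc(O)c3[C@H]3c4c(O)cc(O)cc4O[C@@H](c4ccc(O)cc4)[C@H]3O)[C@@H](c3c(O)cc(O)c4c3O[C@@H](c3ccc(O)cc3)[C@@H](O)[C@@H]4O)[C@H]2O)cc1 | target

Total step count: 25 steps. Longest linear sequence: 16 steps from 1 (steps 1, 2, 4, 5, 7, 9, 10, 11, 12, 19, 20, 21, 22, 23, 24 and 25). The bottom fragment 25 is made in 7 steps from 1 (steps 1 and 13 to 18), and the stock reagent 14 in one step from 13 (step 8).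

Least certain steps

Step 7 (key step). The most likely failure is loss of 3,4-cis selectivity, because the 5-benzyloxy group next to the methide carbon removes the usual geometric preference of the quinone methide. Conjugate addition may also be slow at a carbon bearing a 2,6-disubstituted aryl group, which would let the methide recombine with sulfinate or oligomerise, and the base may epimerise C3 to the trans lactone. The fallback sets out from 7 and returns at 12, and replaces the catalytic enolate by a more nucleophilic stoichiometric enolate under auxiliary control. Lithiated (R)-4-benzyloxazolidin-2-one is acylated with 8 to give the imide (R)-4-benzyl-3-[2-(benzyloxy)acetyl]oxazolidin-2-one F1. Its sodium enolate (NaN(SiMe3)2, THF, −78 °C) is combined with 7 and a second equivalent of the same base, which releases 11 on warming to −40 °C. Conjugate addition, whose enolate face is set by the auxiliary in the sense known for glycolate alkylations, gives the ring-open adduct, the N-acyloxazolidinone of (2S,3R)-2-benzyloxy-3-aryl-3-(2-hydroxyaryl)propanoic acid F2. Its phenoxide closes onto the imide carbonyl with loss of the auxiliary to give 12.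

Step 9. The tetrahedral adduct of an aryl ester may collapse to the phenoxide ketone, which then takes up a second equivalent of the Grignard reagent; the reagent may also deprotonate C3 and scramble the cis pair. The fallback sets out from 12 and returns at 15. The lactone is opened with MeONHMe·HCl and i-PrMgCl (THF, −20 °C) to the phenolic N-methoxy-N-methylamide F3. Two equivalents of 14 then deprotonate the phenol and add once to the amide (ketone synthesis through the stable chelated adduct), and work-up gives the hydroxy ketone that is the ring-chain tautomer of 15.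

Step 21. Double stereodifferentiation may be mismatched, with the top and bottom units opposing the catalyst and lowering facial selectivity, and the crowding around the methide carbon may retard the addition. The fallback sets out from 29 and returns at 31. Lithiated (S)-4-benzyloxazolidin-2-one and 8 give the imide (S)-4-benzyl-3-[2-(benzyloxy)acetyl]oxazolidin-2-one F4. Its sodium enolate adds to 30, released from 29 by a second equivalent of NaN(SiMe3)2, to give the ring-open N-acyloxazolidinone adduct F5, which lactonises with loss of the auxiliary to 31.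

Step 24. Hydride abstraction may compete at the diarylmethine C4–H bonds of the top and middle units, and the new carbinol may be over-oxidised to the ketone. The fallback sets out from 25 and returns at 34; it installs the C4 heteroatom on the monomer, where no diarylmethine is present, and carries it as a sulfide that hard Lewis acids leave alone. DDQ in CH2Cl2/H2O converts 25 into (2S,3S,4R)-3,5,7-tris(benzyloxy)-2-[4-(benzyloxy)phenyl]-8-bromochroman-4-ol F6. 2,6-Dimethylbenzenethiol and BF3·OEt2 at −78 °C then exchange the hydroxyl for sulfur anti to O3, giving the 8-bromo-4-(2,6-dimethylphenylthio)flavan F7. F7 takes the place of 25 in the chemistry of steps 19 to 23: bromine–lithium exchange gives the 8-lithio sulfide F8, and addition to 27 gives the thio carbinol F9. Sulfinate exchange gives the thio sulfone F10, and annulation through the thio quinone methide F11 gives the thio lactone F12. Addition of 14 gives the thio lactol F13, and reduction gives the 4-thio dodeca-O-benzyl trimer F14. Finally AgOSO2CF3 in wet THF at 0 °C ionises F14 at sulfur, and water enters anti to the 3-benzyloxy group to give 34.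

## Further compounds

F1 | step 7 | (R)-4-benzyl-3-[2-(benzyloxy)acetyl]oxazolidin-2-one | O=C(COCc1ccccc1)N1C(=O)OC[C@H]1Cc1ccccc1
F2 | step 7 | (R)-4-benzyl-3-{(2S,3R)-2-(benzyloxy)-3-[2,4-bis(benzyloxy)-6-hydroxyphenyl]-3-[2,4-bis(benzyloxy)-6-(triisopropylsilyloxy)phenyl]propanoyl}oxazolidin-2-one | CC(C)[Si](C(C)C)(C(C)C)Oc1cc(OCc9ccccc9)cc(OCc9ccccc9)c1[C@@H](c1c(OCc9ccccc9)cc(OCc9ccccc9)cc1O)[C@H](OCc9ccccc9)C(=O)N1C(=O)OC[C@H]1Cc1ccccc1
F3 | step 9 | (2S,3R)-2-(benzyloxy)-3-[2,4-bis(benzyloxy)-6-hydroxyphenyl]-3-[2,4-bis(benzyloxy)-6-(triisopropylsilyloxy)phenyl]-N-methoxy-N-methylpropanamide | CC(C)[Si](C(C)C)(C(C)C)Oc1cc(OCc9ccccc9)cc(OCc9ccccc9)c1[C@@H](c1c(OCc9ccccc9)cc(OCc9ccccc9)cc1O)[C@H](OCc9ccccc9)C(=O)N(C)OC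
F4 | step 21 | (S)-4-benzyl-3-[2-(benzyloxy)acetyl]oxazolidin-2-one | O=C(COCc1ccccc1)N1C(=O)OC[C@@H]1Cc1ccccc1
F5 | step 21 | ring-open adduct: (S)-4-benzyl-3-acyloxazolidin-2-one of the 2-(benzyloxy)-3-(B-8-yl)-3-[2,4-bis(benzyloxy)-6-hydroxy-5-(T-4-yl)phenyl]propanoic acid, configured as C3 and C4 of 31 | Oc3c(c(OCc9ccccc9)cc(OCc9ccccc9)c3[C@H]3c4c(OCc9ccccc9)cc(OCc9ccccc9)cc4O[C@@H](c4ccc(OCc9ccccc9)cc4)[C@H]3OCc9ccccc9)[C@@H](c3c(OCc9ccccc9)cc(OCc9ccccc9)c4c3O[C@@H](c3ccc(OCc9ccccc9)cc3)[C@@H](OCc9ccccc9)C4)[C@@H](OCc9ccccc9)C(=O)N2C(=O)OC[C@@H]2Cc2ccccc2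
F6 | step 24 | (2S,3S,4R)-3,5,7-tris(benzyloxy)-2-[4-(benzyloxy)phenyl]-8-bromochroman-4-ol | Brc1c(OCc9ccccc9)cc(OCc9ccccc9)c2c1O[C@@H](c1ccc(OCc9ccccc9)cc1)[C@@H](OCc9ccccc9)[C@@H]2O
F7 | step 24 | 3,5,7-tris(benzyloxy)-2-[4-(benzyloxy)phenyl]-8-bromo-4-(2,6-dimethylphenylthio)chromane, 2,3-cis and 3,4-trans, configured as 25 at C2 and C3 | Brc1c(OCc9ccccc9)cc(OCc9ccccc9)c2c1O[C@@H](c1ccc(OCc9ccccc9)cc1)[C@@H](OCc9ccccc9)[C@@H]2Sc1c(C)cccc1C
F8 | step 24 | 8-lithio derivative of F7 | [Li]c1c(OCc9ccccc9)cc(OCc9ccccc9)c2c1O[C@@H](c1ccc(OCc9ccccc9)cc1)[C@@H](OCc9ccccc9)[C@@H]2Sc1c(C)cccc1C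
F9 | step 24 | 4-(2,6-dimethylphenylthio) analogue of 28 (sulfur on bottom C4, trans to the 3-benzyloxy group) | Oc1c(C(O)c3c(OCc9ccccc9)cc(OCc9ccccc9)c4c3O[C@@H](c3ccc(OCc9ccccc9)cc3)[C@@H](OCc9ccccc9)[C@@H]4Sc3c(C)cccc3C)c(OCc9ccccc9)cc(OCc9ccccc9)c1[C@H]3c4c(OCc9ccccc9)cc(OCc9ccccc9)cc4O[C@@H](c4ccc(OCc9ccccc9)cc4)[C@H]3OCc9ccccc9
F10 | step 24 | 4-(2,6-dimethylphenylthio) analogue of 29 | Oc1c(C(c3c(OCc9ccccc9)cc(OCc9ccccc9)c4c3O[C@@H](c3ccc(OCc9ccccc9)cc3)[C@@H](OCc9ccccc9)[C@@H]4Sc3c(C)cccc3C)S(=O)(=O)c3ccc(C)cc3)c(OCc9ccccc9)cc(OCc9ccccc9)c1[C@H]3c4c(OCc9ccccc9)cc(OCc9ccccc9)cc4O[C@@H](c4ccc(OCc9ccccc9)cc4)[C@H]3OCc9ccccc9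
F11 | step 24 | 4-(2,6-dimethylphenylthio) analogue of 30 | O=C1C(=Cc3c(OCc9ccccc9)cc(OCc9ccccc9)c4c3O[C@@H](c3ccc(OCc9ccccc9)cc3)[C@@H](OCc9ccccc9)[C@@H]4Sc3c(C)cccc3C)C(OCc9ccccc9)=CC(OCc9ccccc9)=C1[C@H]3c4c(OCc9ccccc9)cc(OCc9ccccc9)cc4O[C@@H](c4ccc(OCc9ccccc9)cc4)[C@H]3OCc9ccccc9
F12 | step 24 | 4-(2,6-dimethylphenylthio) analogue of 31 | O=C2Oc3c(c(OCc9ccccc9)cc(OCc9ccccc9)c3[C@H]3c4c(OCc9ccccc9)cc(OCc9ccccc9)cc4O[C@@H](c4ccc(OCc9ccccc9)cc4)[C@H]3OCc9ccccc9)[C@@H](c3c(OCc9ccccc9)cc(OCc9ccccc9)c4c3O[C@@H](c3ccc(OCc9ccccc9)cc3)[C@@H](OCc9ccccc9)[C@@H]4Sc3c(C)cccc3C)[C@H]2OCc9ccccc9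
F13 | step 24 | 4-(2,6-dimethylphenylthio) analogue of 32 | OC2(c3ccc(OCc9ccccc9)cc3)Oc3c(c(OCc9ccccc9)cc(OCc9ccccc9)c3[C@H]3c4c(OCc9ccccc9)cc(OCc9ccccc9)cc4O[C@@H](c4ccc(OCc9ccccc9)cc4)[C@H]3OCc9ccccc9)[C@@H](c3c(OCc9ccccc9)cc(OCc9ccccc9)c4c3O[C@@H](c3ccc(OCc9ccccc9)cc3)[C@@H](OCc9ccccc9)[C@@H]4Sc3c(C)cccc3C)[C@H]2OCc9ccccc9
F14 | step 24 | 4-(2,6-dimethylphenylthio) analogue of 33 (dodeca-O-benzyl trimer with sulfur on bottom C4) | c9ccccc9COc1ccc([C@H]2Oc3c(c(OCc9ccccc9)cc(OCc9ccccc9)c3[C@H]3c4c(OCc9ccccc9)cc(OCc9ccccc9)cc4O[C@@H](c4ccc(OCc9ccccc9)cc4)[C@H]3OCc9ccccc9)[C@@H](c3c(OCc9ccccc9)cc(OCc9ccccc9)c4c3O[C@@H](c3ccc(OCc9ccccc9)cc3)[C@@H](OCc9ccccc9)[C@@H]4Sc3c(C)cccc3C)[C@H]2OCc9ccccc9)cc1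
A1 | alternative 1 | diene: 1-[1-(4-benzyloxyphenyl)prop-2-enyloxy]-3,5-bis(benzyloxy)-2-[1-(B-8-yl)ethenyl]benzene, allylic carbon configured as middle C2 of the target | C=C[C@@H](c1ccc(OCc9ccccc9)cc1)Oc1cc(OCc9ccccc9)cc(OCc9ccccc9)c1C(=C)c1c(OCc9ccccc9)cc(OCc9ccccc9)c2c1O[C@@H](c1ccc(OCc9ccccc9)cc1)[C@@H](OCc9ccccc9)C2
A2 | alternative 1 | 2-(4-benzyloxyphenyl)-4-(B-8-yl)-5,7-bis(benzyloxy)-2H-chromene, C2 configured as in the target | c9ccccc9COc1ccc([C@H]2Oc3c(c(OCc9ccccc9)cc(OCc9ccccc9)c3)C(c3c(OCc9ccccc9)cc(OCc9ccccc9)c4c3O[C@@H](c3ccc(OCc9ccccc9)cc3)[C@@H](OCc9ccccc9)C4)=C2)cc1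
A3 | alternative 2 | enol ether: 1-[1-(4-benzyloxyphenyl)ethenyloxy]-3,5-bis(benzyloxy)-2-{1-[2,4-bis(benzyloxy)-6-(triisopropylsilyloxy)phenyl]prop-2-enyl}benzene, methine configured as top C4 | CC(C)[Si](C(C)C)(C(C)C)Oc1cc(OCc9ccccc9)cc(OCc9ccccc9)c1[C@H](C=C)c1c(OCc9ccccc9)cc(OCc9ccccc9)cc1OC(=C)c1ccc(OCc9ccccc9)cc1
A4 | alternative 2 | 2-(4-benzyloxyphenyl)-4-[2,4-bis(benzyloxy)-6-(triisopropylsilyloxy)phenyl]-5,7-bis(benzyloxy)-4H-chromene, C4 configured as top C4 | CC(C)[Si](C(C)C)(C(C)C)Oc1cc(OCc9ccccc9)cc(OCc9ccccc9)c1[C@@H]1C=C(c2ccc(OCc9ccccc9)cc2)Oc2cc(OCc9ccccc9)cc(OCc9ccccc9)c12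
A5 | alternative 3 | α-benzyloxy aldehyde: top–middle dimer whose middle C4 carries a 2,4-bis(benzyloxy)-6-[(1S,2R)-2-(benzyloxy)-1-(4-benzyloxyphenyl)-3-oxopropoxy]phenyl group (bottom ring C open between C4 and C4a) | c9ccccc9COc1ccc([C@H]2Oc3c(c(OCc9ccccc9)cc(OCc9ccccc9)c3[C@H]3c4c(OCc9ccccc9)cc(OCc9ccccc9)cc4O[C@@H](c4ccc(OCc9ccccc9)cc4)[C@H]3OCc9ccccc9)[C@@H](c3c(OCc9ccccc9)cc(OCc9ccccc9)cc3O[C@@H](c3ccc(OCc9ccccc9)cc3)[C@@H](OCc9ccccc9)C=O)[C@H]2OCc9ccccc9)cc1
A6 | alternative 3 | dodeca-O-benzyl ether of the target with the free bottom C4 hydroxyl (identical with 34) | c9ccccc9COc1ccc([C@H]2Oc3c(c(OCc9ccccc9)cc(OCc9ccccc9)c3[C@H]3c4c(OCc9ccccc9)cc(OCc9ccccc9)cc4O[C@@H](c4ccc(OCc9ccccc9)cc4)[C@H]3OCc9ccccc9)[C@@H](c3c(OCc9ccccc9)cc(OCc9ccccc9)c4c3O[C@@H](c3ccc(OCc9ccccc9)cc3)[C@@H](OCc9ccccc9)[C@@H]4O)[C@H]2OCc9ccccc9)cc1
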